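**Retrosynthetic overview**

- The plan rests on ring B. Ring A of the tetralin (C4a, C5, C6, C7, C8, C8a, carrying both methoxy groups) is cut at C8–C8a and C4a–C5. What remains is a cyclohexanone (C4a as carbonyl carbon, C8a and C4 as its α-carbons) bearing the contiguous all-trans triad C1 (aryl), C2 (methyl), C3 (methyl).
- Ring B is made first: (R)-4-methylcyclohex-2-enone by enamine Michael addition and aldol condensation. The C3 methyl group follows by cuprate addition, with the unsaturation for the next addition placed beforehand through an α′-phenylthio group.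
- Ring C is attached as a unit by ligand-controlled rhodium 1,4-arylation. Silylation of the enolate fixes the enol ether with its nucleophilic carbon at C8a.
- Ring A is made last: Mukaiyama–Michael addition to 3-methoxybut-3-en-2-one (C8–C8a), aldol condensation (C4a–C5), then non-acidic dehydrogenation to the phenol and O-methylation.

Key step: step 8

Assumption: the target as drawn is (1S,2S,3R). The two centres created in ring A in step 8 (C8a drawn trans to H-1, C7 unspecified) are removed in step 9, so their configuration is immaterial.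

**Route**

Step 1
Reactants: 1 propanal; 2 but-3-en-2-one
Product: 3 (R)-2-methyl-5-oxohexanal
Conditions: (S)-2-(methoxydiphenylmethyl)pyrrolidine (5 mol%), ethyl 3,4-dihydroxybenzoate (20 mol%), neat, 4 °C
Reagents that add atoms: none
Why: Enamine-mediated Michael addition of propanal to the vinyl ketone, in which the methoxydiphenylmethyl group of the (S)-pyrrolidine blocks one face of the E-enamine so that the acceptor is taken up on the other face and C2 should be formed R.

Step 2
Reactants: 3 (R)-2-methyl-5-oxohexanal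
Product: 5 (R)-4-methylcyclohex-2-en-1-one, via ketol 4 (not isolated)
Conditions: KOH (0.1 M aq.), nBu4NOH (cat.), Et2O/THF, reflux
Reagents that add atoms: none
Why: Intramolecular aldol condensation [6-(enolendo)-exo-trig attack of the methyl-ketone enolate on the aldehyde, then E1cB dehydration of ketol 4]; the stereocentre is not a reacting atom, and dilute two-phase base should keep epimerisation of the α-branched aldehyde slow relative to ring closure.

Step 3
Reactants: 5 (R)-4-methylcyclohex-2-en-1-one
Product: 6 (4R)-4-methyl-6-(phenylsulfanyl)cyclohex-2-en-1-one (C6 epimers)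
Conditions: LiN(iPr)2, THF, −78 °C; then S-phenyl benzenethiosulfonate, −78→0 °C
Reagents that add atoms: S-phenyl benzenethiosulfonate, O=S(=O)(Sc1ccccc1)c1ccccc1
Why: Kinetic deprotonation of a cyclohex-2-enone removes the α′ proton (C6) to give the cross-conjugated dienolate, which is sulfenylated by the thiosulfonate (enolate sulfenylation); C4 is untouched and the new C6 centre forms as a mixture that does not matter because it is removed in step 5.

Step 4
Reactants: 6 (4R)-4-methyl-6-(phenylsulfanyl)cyclohex-2-en-1-one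
Product: 7 (4R,5R)-4,5-dimethyl-2-(phenylsulfanyl)cyclohexan-1-one (C2 epimers)
Conditions: Me2CuLi (from MeLi and CuI), Et2O, −78→−30 °C; aqueous work-up
Reagents that add atoms: lithium dimethylcuprate, [Li+].C[Cu-]C
Why: 1,4-Addition of the lithium dialkylcuprate, the methyl group entering C3 of the enone anti to the neighbouring C4 methyl group as is usual for 4-substituted cyclohexenones (this sets the trans-dimethyl pair), while the thioether is inert to the cuprate.

Step 5
Reactants: 7 (4R,5R)-4,5-dimethyl-2-(phenylsulfanyl)cyclohexan-1-one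
Product: 9 (4S,5R)-4,5-dimethylcyclohex-2-en-1-one, via sulfoxide 8 (not isolated)
Conditions: mCPBA (1.0 equiv), CH2Cl2, −78 °C; then toluene, CaCO3, 110 °C
Reagents that add atoms: none
Why: Oxidation to the sulfoxide and thermal syn-elimination of benzenesulfenic acid, which can only take a hydrogen from C3 and so places the new C=C on the side away from the methyl-bearing carbons without any regiochemical choice; no stereocentre is formed or touched.

Step 6
Reactants: 9 (4S,5R)-4,5-dimethylcyclohex-2-en-1-one; 10 4-bromo-1,2-dimethoxybenzene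
Product: 14 trimethylsilyl enol ether of all-trans 3-(3,4-dimethoxyphenyl)-4,5-dimethylcyclohexanone (double bond C1=C2; 3R,4S,5R), via aryllithium 11 (not isolated), via aryltitanium 12 (not isolated), via titanium enolate 13 (not isolated)
Conditions: 10, nBuLi, THF, −78 °C; ClTi(OiPr)3, −78→20 °C; add to 9, [Rh(OH)((R)-binap)]2 (3 mol% Rh), THF, 20 °C; then LiOiPr, Me3SiCl
Reagents that add atoms: chlorotrimethylsilane, C[Si](C)(C)Cl
Why: Rhodium-catalysed asymmetric 1,4-addition of an aryltitanium reagent (Hayashi–Miyaura-type conjugate arylation): the aryl–rhodium species should insert the enone on the face selected by (R)-BINAP, which is the face anti to the adjacent C4 methyl group, so that ligand and γ-substituent reinforce each other against the 1,3-interaction with the C5 methyl group, and the titanium enolate is silylated before it can equilibrate, which locks the enol double bond next to the aryl-bearing carbon.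

Step 7
Reactants: 15 3,3-dimethoxybutan-2-one
Product: 16 3-methoxybut-3-en-2-one
Conditions: TsOH·H2O (cat.), hydroquinone (trace), 150 °C, MeOH distilled off; product distilled and used fresh
Reagents that add atoms: none
Why: Acid-catalysed loss of methanol from the ketal (enol ether formation), driven by removal of methanol by distillation.

Step 8
Reactants: 14 trimethylsilyl enol ether (3R,4S,5R); 16 3-methoxybut-3-en-2-one
Product: 19 7-methoxy octalenone (1R,2S,3R,8aS in target numbering; C7 epimers), via diketone 17 (not isolated), via ketol 18 (not isolated)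
Conditions: Sc(OTf)3 (10 mol%), CH2Cl2, −78→−40 °C; aq. NaHCO3; crude in MeOH, KOH, 0→20 °C
Reagents that add atoms: none
Why: Sc(OTf)3 chelates the carbonyl and methoxy oxygens of 16, and the enol ether carbon C8a of 14 adds to its CH2 terminus (Mukaiyama–Michael addition, C8–C8a), the silyl group being lost on work-up to leave diketone 17. KOH then forms the methyl-ketone enolate, whose carbon C5 attacks the ring carbonyl C4a in a 6-(enolendo)-exo-trig aldol closure, and E1cB loss of water from ketol 18 gives the conjugated enone 19. The closest known reaction type is the Lewis-acid variant of the Robinson annulation between a regiodefined silyl enol ether and an α-substituted vinyl ketone. C8a is set by attack anti to the aryl group on C1 (and can epimerise to the same trans arrangement), C7 is uncontrolled, and both centres vanish on aromatisation. The selectivity that matters is C8a against C4 as the nucleophilic α-carbon, and it is fixed by the position of the enol ether double bond made in step 6; the bridged aldol from C4 onto C6 cannot dehydrate and should revert. Base and not acid is used for the closure because the dienol form of 19 would aromatise by loss of methanol.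

Step 9
Reactants: 19 7-methoxy octalenone
Product: 22 (5S,6S,7R)-5-(3,4-dimethoxyphenyl)-3-methoxy-6,7-dimethyl-5,6,7,8-tetrahydronaphthalen-2-ol, via silyl dienol ether 20 (not isolated), via dienone 21 (not isolated)
Conditions: LiN(iPr)2, THF, −78 °C; Me3SiCl; then Pd(OAc)2 (1.1 equiv), MeCN, 20 °C
Reagents that add atoms: none
Why: Kinetic α′-deprotonation at C7 and O-silylation give the cross-conjugated silyl dienol ether, Saegusa–Ito dehydrogenation introduces the C7=C8 double bond, and the resulting cyclohexa-2,5-dienone with hydrogen on C8a should tautomerise at once to the phenol, which removes the C7 and C8a centres and leaves C1, C2 and C3 untouched.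

Step 10
Reactants: 22 phenol (5S,6S,7R)
Product: 23 galbulin, (1S,2S,3R)-1-(3,4-dimethoxyphenyl)-6,7-dimethoxy-2,3-dimethyl-1,2,3,4-tetrahydronaphthalene
Conditions: MeI, K2CO3, acetone, reflux
Reagents that add atoms: iodomethane, CI
Why: Williamson O-methylation of the phenoxide; no stereocentre is involved.

**Compound list**

1 | propanal | CCC=O | starting material
2 | but-3-en-2-one (methyl vinyl ketone) | CC(=O)C=C | starting material
3 | (R)-2-methyl-5-oxohexanal | O=C[C@H](C)CCC(C)=O | intermediate
4 | ketol, (4R)-3-hydroxy-4-methylcyclohexan-1-one (C3 epimers; not isolated) | O=C1CC(O)[C@H](C)CC1 | intermediate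
5 | (R)-4-methylcyclohex-2-en-1-one | O=C1C=C[C@H](C)CC1 | intermediate
6 | (4R)-4-methyl-6-(phenylsulfanyl)cyclohex-2-en-1-one (C6 epimers) | O=C1C=C[C@H](C)CC1Sc1ccccc1 | intermediate
7 | (4R,5R)-4,5-dimethyl-2-(phenylsulfanyl)cyclohexan-1-one (trans-dimethyl; C2 epimers) | O=C1C[C@@H](C)[C@H](C)CC1Sc1ccccc1 | intermediate
8 | sulfoxide, (4R,5R)-4,5-dimethyl-2-(phenylsulfinyl)cyclohexan-1-one (not isolated) | O=C1C[C@@H](C)[C@H](C)CC1S(=O)c1ccccc1 | intermediate
9 | (4S,5R)-4,5-dimethylcyclohex-2-en-1-one (trans) | O=C1C=C[C@@H](C)[C@H](C)C1 | intermediate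
10 | 4-bromo-1,2-dimethoxybenzene (4-bromoveratrole) | COc1ccc(Br)cc1OC | starting material
11 | (3,4-dimethoxyphenyl)lithium (not isolated) | COc1ccc([Li])cc1OC | intermediate
12 | (3,4-dimethoxyphenyl)titanium triisopropoxide (not isolated) | COc1ccc([Ti](OC(C)C)(OC(C)C)OC(C)C)cc1OC | intermediate
13 | titanium enolate, [(3R,4S,5R)-3-(3,4-dimethoxyphenyl)-4,5-dimethylcyclohex-1-en-1-yl]oxytitanium triisopropoxide (not isolated) | COc1ccc([C@H]2C=C(O[Ti](OC(C)C)(OC(C)C)OC(C)C)C[C@@H](C)[C@@H]2C)cc1OC | intermediate
14 | trimethyl{[(3R,4S,5R)-3-(3,4-dimethoxyphenyl)-4,5-dimethylcyclohex-1-en-1-yl]oxy}silane (aryl, methyl, methyl all trans) | COc1ccc([C@H]2C=C(O[Si](C)(C)C)C[C@@H](C)[C@@H]2C)cc1OC | intermediate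
15 | 3,3-dimethoxybutan-2-one | CC(=O)C(C)(OC)OC | starting material
16 | 3-methoxybut-3-en-2-one | CC(=O)C(=C)OC | intermediate
17 | diketone, (2S,3R,4S,5R)-3-(3,4-dimethoxyphenyl)-2-(2-methoxy-3-oxobutyl)-4,5-dimethylcyclohexan-1-one (side-chain methoxy carbon as epimers; not isolated) | COc1ccc([C@H]2[C@H](CC(OC)C(C)=O)C(=O)C[C@@H](C)[C@@H]2C)cc1OC | intermediate
18 | ketol, 4a-hydroxy-7-methoxy decalin-6-one with the ring B substituents of 19 (C4a and C7 epimers; not isolated) | COc1ccc([C@H]2[C@@H]3CC(OC)C(=O)CC3(O)C[C@@H](C)[C@@H]2C)cc1OC | intermediate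
19 | 7-methoxy octalenone, (1R,2S,3R,8aS)-1-(3,4-dimethoxyphenyl)-7-methoxy-2,3-dimethyl-2,3,4,7,8,8a-hexahydronaphthalen-6(1H)-one (target numbering; C7 epimers) | COc1ccc([C@H]2[C@@H]3CC(OC)C(=O)C=C3C[C@@H](C)[C@@H]2C)cc1OC | intermediate
20 | silyl dienol ether, 7-methoxy-6-(trimethylsilyloxy)-4a(5),6-diene derived from 19 (not isolated) | COc1ccc([C@H]2[C@@H]3CC(OC)=C(O[Si](C)(C)C)C=C3C[C@@H](C)[C@@H]2C)cc1OC | intermediate
21 | dienone, 1-(3,4-dimethoxyphenyl)-7-methoxy-2,3-dimethyl-2,3,4,8a-tetrahydronaphthalen-6(1H)-one (target numbering; not isolated) | COc1ccc([C@H]2[C@@H]3C=C(OC)C(=O)C=C3C[C@@H](C)[C@@H]2C)cc1OC | intermediate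
22 | (5S,6S,7R)-5-(3,4-dimethoxyphenyl)-3-methoxy-6,7-dimethyl-5,6,7,8-tetrahydronaphthalen-2-ol | COc1ccc([C@H]2c3cc(OC)c(O)cc3C[C@@H](C)[C@@H]2C)cc1OC | intermediate
23 | galbulin, (1S,2S,3R)-1-(3,4-dimethoxyphenyl)-6,7-dimethoxy-2,3-dimethyl-1,2,3,4-tetrahydronaphthalene | COc1ccc([C@H]2c3cc(OC)c(OC)cc3C[C@@H](C)[C@@H]2C)cc1OC | target

**Step count**

Total step count: 10. Longest linear sequence: 9 steps (steps 1 to 6, then 8, 9 and 10); step 7 is a one-step side branch.

**Steps most likely to fail**

1. Step 8 (key step).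
What may go wrong: the α-methoxy enone is a weakly electrophilic, acid-labile enol ether, so its hydrolysis or oligomerisation at the Lewis acid may outrun addition to the hindered carbon C8a; in the base step, retro-Michael cleavage may compete with ring closure.
Fallback (sets out from 14 and 2, returns at 19): the C7 oxygen is introduced after ring closure instead of arriving with the four-carbon unit. Compound 14 is added to but-3-en-2-one 2 (TiCl4, CH2Cl2, −78 °C) to give the diketone (2S,3R,4S,5R)-3-(3,4-dimethoxyphenyl)-4,5-dimethyl-2-(3-oxobutyl)cyclohexan-1-one F1. KOH in MeOH closes and dehydrates it to the octalenone without the C7 methoxy group F2. LiN(iPr)2 and Me3SiCl at −78 °C give the cross-conjugated silyl dienol ether F3. Rubottom oxidation (mCPBA, NaHCO3, CH2Cl2, then Et3N·3HF) gives the 7-hydroxy octalenone F4. Ag2O and MeI convert F4 into 19.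

2. Step 6.
What may go wrong: poor facial selectivity, with the aryl group delivered syn to the C4 methyl group, if the preference for axial attack trans to the C5 methyl group is not overridden by the ligand; the insertion may also be slow on this 4,5-disubstituted enone.
Fallback (sets out from 10 and 2, returns at 19): the triad is assembled under thermodynamic control by a Diels–Alder route.
- Heck reaction of 10 with 2 (Pd(OAc)2, P(o-tol)3, Et3N, DMF, 100 °C) gives (E)-4-(3,4-dimethoxyphenyl)but-3-en-2-one F5.
- iPr3SiOTf and Et3N give the 2-silyloxy diene F6.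
- Cycloaddition with diethyl fumarate, catalysed by the cationic oxazaborolidine made from α,α-diphenylprolinol, o-tolylboroxine and HNTf2 (the enantiomer that forms the aryl-bearing carbon as in 14), gives the cyclohexene diester F7, with the aryl group cis to the neighbouring ester.
- NaOEt in EtOH equilibrates both ester-bearing carbons to the all-equatorial, all-trans diester F8.
- LiAlH4 gives the diol F9, TsCl in pyridine gives the bis-tosylate F10, and LiBHEt3 gives the triisopropylsilyl analogue of 14, F11.
- F11 is taken through step 8 in place of 14 to reach 19.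

3. Step 9.
What may go wrong: deprotonation at the γ-position instead of C7, followed by loss of methanol from the resulting dienol ether during the palladium step, which would aromatise ring A without the C7 oxygen; incomplete dehydrogenation is the other failure.
Fallback (sets out from 19, returns at 23): C7 is raised to the ketone level by oxygenation instead of dehydrogenating the ring. The potassium enolate of 19 (KN(SiMe3)2, THF, −78 °C) is hydroxylated with 2-(phenylsulfonyl)-3-phenyloxaziridine to the 7-hydroxy-7-methoxy ketone F12. On work-up with aqueous NH4Cl and brief stirring with AcOH it loses methanol and tautomerises to the catechol F13. MeI and K2CO3 in acetone methylate both phenols to give 23.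

**Further compounds**

F1 | step 8 | (2S,3R,4S,5R)-3-(3,4-dimethoxyphenyl)-4,5-dimethyl-2-(3-oxobutyl)cyclohexan-1-one | COc1ccc([C@H]2[C@H](CCC(C)=O)C(=O)C[C@@H](C)[C@@H]2C)cc1OC
F2 | step 8 | (1R,2S,3R,8aS)-1-(3,4-dimethoxyphenyl)-2,3-dimethyl-2,3,4,7,8,8a-hexahydronaphthalen-6(1H)-one (target numbering) | COc1ccc([C@H]2[C@@H]3CCC(=O)C=C3C[C@@H](C)[C@@H]2C)cc1OC
F3 | step 8 | cross-conjugated trimethylsilyl dienol ether of F2 (6-silyloxy-4a(5),6-diene) | COc1ccc([C@H]2[C@@H]3CC=C(O[Si](C)(C)C)C=C3C[C@@H](C)[C@@H]2C)cc1OC
F4 | step 8 | 7-hydroxy octalenone, 1-(3,4-dimethoxyphenyl)-7-hydroxy-2,3-dimethyl-2,3,4,7,8,8a-hexahydronaphthalen-6(1H)-one (C7 epimers) | COc1ccc([C@H]2[C@@H]3CC(O)C(=O)C=C3C[C@@H](C)[C@@H]2C)cc1OC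
F5 | step 6 | (E)-4-(3,4-dimethoxyphenyl)but-3-en-2-one | COc1ccc(/C=C/C(C)=O)cc1OC
F6 | step 6 | (E)-{[4-(3,4-dimethoxyphenyl)buta-1,3-dien-2-yl]oxy}tri(propan-2-yl)silane | COc1ccc(/C=C/C(=C)O[Si](C(C)C)(C(C)C)C(C)C)cc1OC
F7 | step 6 | diethyl 3-(3,4-dimethoxyphenyl)-5-(triisopropylsilyloxy)cyclohex-4-ene-1,2-dicarboxylate (aryl cis to C2 ester, esters trans) | COc1ccc([C@H]2C=C(O[Si](C(C)C)(C(C)C)C(C)C)C[C@H](C(=O)OCC)[C@H]2C(=O)OCC)cc1OC
F8 | step 6 | diethyl 3-(3,4-dimethoxyphenyl)-5-(triisopropylsilyloxy)cyclohex-4-ene-1,2-dicarboxylate (all trans) | COc1ccc([C@H]2C=C(O[Si](C(C)C)(C(C)C)C(C)C)C[C@@H](C(=O)OCC)[C@@H]2C(=O)OCC)cc1OC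
F9 | step 6 | all-trans [3-(3,4-dimethoxyphenyl)-5-(triisopropylsilyloxy)cyclohex-4-ene-1,2-diyl]dimethanol | COc1ccc([C@H]2C=C(O[Si](C(C)C)(C(C)C)C(C)C)C[C@@H](CO)[C@@H]2CO)cc1OC
F10 | step 6 | bis(4-methylbenzenesulfonate) of F9 | COc1ccc([C@H]2C=C(O[Si](C(C)C)(C(C)C)C(C)C)C[C@@H](COS(=O)(=O)c3ccc(C)cc3)[C@@H]2COS(=O)(=O)c4ccc(C)cc4)cc1OC
F11 | step 6 | {[(3R,4S,5R)-3-(3,4-dimethoxyphenyl)-4,5-dimethylcyclohex-1-en-1-yl]oxy}tri(propan-2-yl)silane | COc1ccc([C@H]2C=C(O[Si](C(C)C)(C(C)C)C(C)C)C[C@@H](C)[C@@H]2C)cc1OC
F12 | step 9 | 7-hydroxy-7-methoxy octalenone, 1-(3,4-dimethoxyphenyl)-7-hydroxy-7-methoxy-2,3-dimethyl-2,3,4,7,8,8a-hexahydronaphthalen-6(1H)-one | COc1ccc([C@H]2[C@@H]3CC(O)(OC)C(=O)C=C3C[C@@H](C)[C@@H]2C)cc1OC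
F13 | step 9 | (5S,6S,7R)-5-(3,4-dimethoxyphenyl)-6,7-dimethyl-5,6,7,8-tetrahydronaphthalene-2,3-diol | COc1ccc([C@H]2c3cc(O)c(O)cc3C[C@@H](C)[C@@H]2C)cc1OC
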